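The easy step first: in the amber flask the substrate reads 0% at 3.00 h, so from there on the question is what becomes of the material already converted, not how fast it converts.

| flask | substrate | reagent | initiator | temperature | remark | time |
|---|---|---|---|---|---|---|
| amber | 1.7 M | 1.78 M | 85 mM | 40 °C | the very flask that is asked about, followed so far |  |
| green | 1.7 M | 1.78 M | 85 mM | 25 °C | run made earlier |  |
| flask | 1.7 M | 1.78 M | 85 mM | 40 °C |  | 8.0 h |

| run | time / h | target / % | substrate / % |
|---|---|---|---|
| amber | 0.667 | 38.2 | 10.2 |
| amber | 1.50 | 26.5 | 1.1 |
| amber | 3.00 | 28.0 | 0 |
| amber | 5.00 | 26.3 | 0 |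
| green | 1.33 | 55.7 | 20.5 |
| green | 3.00 | 37.8 | 9.0 |
| green | 6.00 | 19.6 | 1.5 |
| green | 10.0 | 12.0 | 0 |

(readings scatter by 1 percentage point)

- the volume of additions can be left aside
- the numbers in the tables scatter with a standard deviation of 1 percentage point

- west: at 8.0 h raise the temperature by 25 K, then wait 15 h
- north: at 8.0 h take out 90% of the by-product then present, then wait 15 h
- south: change nothing and wait 15 h more

1. target, in percent of the substrate first charged, at 8.0 h
2. the remedy with the largest gain of target, or "none" below 2 percentage points (west / north / south / none)
3. target present, in percent of the substrate first charged, after west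
4. target present, in percent of the substrate first charged, after south

Anna holds that the target suffers a one-way loss that stopped. Between 0.667 h and 1.50 h the amber target falls from 38.2% to 26.5%, a rate of 0.439 h⁻¹. Continued to 5.00 h, that rate gives 5.70%, but the reading is 26.3%. So she says the initiator stopped working and the flat readings belong to a dead flask, while the cooler green run, ending at 12.0%, merely lost target for longer. On her view, heating the amber flask gains nothing.

Ben holds that the target balances against a partner. He reads the standing share, the part of the substrate charged that stands as target once the target stops moving: the mean of the last amber readings gives 26.9%. The green run's last reading is lower, so he expects a hotter flask to hold a larger share. A falling target that meets its share is where kinetic control hands over to thermodynamic control, and that crossing comes by 1.50 h in the amber run, while the green target is still falling from 19.6% to 12.0% between 6.00 h and 10.0 h.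

My own reckoning takes Ben's side: the target at 8.0 h is the share, 26.9%, and waiting leaves it there. Anna agrees on those two numbers, so west separates them.

The forecast, which is Ben's, says “Reversible target ⇌ by-product fits best”. It gives 27% now (25.8% to 28.2%), west as the remedy, 60% after west (40% to 76%) and 27% after south (25% to 28.5%).

The simulation gives 26.7% now, 65.9% after west, a gain of 39 points, and 26.7% after south.

    initiator → 2 initiating radical (k = 1.40 × 10⁻⁴ s⁻¹, Ea = 104 kJ mol⁻¹)
    substrate + initiating radical → capped initiator + first chain carrier (k = 7000 M⁻¹ s⁻¹, Ea = 36.0 kJ mol⁻¹)
    reagent + first chain carrier ⇌ target + second chain carrier (K = 1.50, k = 14000 M⁻¹ s⁻¹, Ea = 14.0 kJ mol⁻¹, ΔH = −25.0 kJ mol⁻¹)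
    substrate + second chain carrier → by-product + first chain carrier (k = 330 M⁻¹ s⁻¹, Ea = 37.0 kJ mol⁻¹)
    2 first chain carrier → ended chains (k = 2.00 × 10⁶ M⁻¹ s⁻¹, Ea = 13.0 kJ mol⁻¹)
    target ⇌ isomer of the product (K = 2.50, k = 6.00 × 10⁻⁴ s⁻¹, Ea = 90.0 kJ mol⁻¹, ΔH = −63.0 kJ mol⁻¹)
    (constants at 40 °C)

West lifts the target by 39 points, against Anna's view, and the partner is the isomer of the product. Anna keeps the stretch above the share, where the amber target does fall, down to the reading at 1.50 h, though with the way back counted: target and isomer of the product relax with a half-life of 0.229 h, shorter than 8.0 h. After that reading the share holds: 26.9% read against 26.7%. The neighbour flask with 1.1 M of reagent has 0.647 equiv of it, the limiting reagent, so target and isomer of the product together can reach 64.7% of the substrate charged. In the asked flask they hold 93.5%, so the share, taken per that sum, gives 18.6% in the neighbour. The neighbour holds 18.5% target at 8.00 h, with reagent at 0% and substrate at 25.5%.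

All runs are simulated with constants of no real substance, and the scatter is random.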